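**Retrosynthetic overview**

- The strategy rests on one feature (pyran numbered O1, C2–C6; cyclohexane C1'–C6'): pyran atoms C3, C4, C5, C6 and one C6 methyl are a 5-methylfuran-2-yl group in oxidised form, bonded to the quaternary ether carbon C2 that also carries a methyl and C1'.
- C4'–Cl and C5'–Br come from a cyclohexene through an O1'–C4' bridged bromo ether; C4'=C5' by ring-closing metathesis; C1' from the ester carbon (Weinreb amide, ketone, allyl addition).
- On the pyran, C5–Br comes from bromide conjugate addition to the enone, C3–OH from a CBS reduction, and the second C6 methyl from AlMe3 on the hemiketal.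
- The pyranone ring (O1–C6 bond) comes from an anodic Achmatowicz ring expansion of furyl lactate 3, made from 2-methylfuran and methyl pyruvate by a Cu–bisoxazoline Friedel–Crafts addition.
- Ring order: pyran (step 2), cyclohexene (step 10), transient 7-oxabicyclo[2.2.1]heptane (step 11, opened in step 12).

Key step: step 2

Remark: hemiketal 6 is expected as an anomer mixture (one anomer is drawn); this centre becomes the gem-dimethyl carbon in step 3.
Assumption: the (S,S)-tert-butyl-bisoxazoline is taken to give the S carbinol by si-face attack; if the sense is opposite, the (R,R)-ligand is used.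

**Step 1**
Reactants: 1 2-methylfuran; 2 methyl pyruvate
Product: 3 methyl (2S)-2-hydroxy-2-(5-methylfuran-2-yl)propanoate
Conditions: Cu(OTf)2 (10 mol%), (S,S)-t-Bu-bisoxazoline (11 mol%), Et2O, 0 °C to rt
Reagents that add atoms: none
Why: Friedel–Crafts hydroxyalkylation in which pyruvate chelates the square-planar Cu(II)–bisoxazoline, the tert-butyl groups block one carbonyl face and the free C5 position of the furan attacks the si face, which sets the quaternary carbinol as S.

**Step 2**
Reactants: 3 methyl (2S)-2-hydroxy-2-(5-methylfuran-2-yl)propanoate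
Product: 6 methyl (2S)-6-hydroxy-2,6-dimethyl-3-oxo-3,6-dihydro-2H-pyran-2-carboxylate, via dimethoxydihydrofuran 4 (not isolated), via ene-dione 5 (not isolated)
Conditions: graphite anode, steel cathode, undivided cell, Et4NOTs, MeOH, −10 °C, constant current (about 2.2 F/mol); then THF, 1% aq. H2SO4, 0 °C to rt
Reagents that add atoms: water, O
Why: This is the Achmatowicz rearrangement in its electrochemical form: two-electron anodic oxidation of the furan and capture by methanol at both α-carbons gives the 2,5-dimethoxy-2,5-dihydrofuran 4, whose two ketal centres are hydrolysed by aqueous acid to the (Z)-ene-dione 5. The tertiary hydroxyl of 5 then adds to the distal methyl ketone in a 6-exo-trig hemiketalisation, which forms the O1–C6 bond and closes the pyranone ring; the Z geometry inherited from the furan places the two groups within reach. The closest known reaction is the Achmatowicz ring expansion of furyl carbinols run through 2,5-dimethoxylation. No lasting stereocentre is made, since C2 is quaternary and cannot epimerise and the hemiketal carbon C6 becomes the gem-dimethyl carbon in step 3. Only chemoselectivity is needed, and it is secured because the electron-rich furan is oxidised at a much lower potential than the ester or the tertiary alcohol, which has no carbinol hydrogen.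

**Step 3**
Reactants: 6 methyl (2S)-6-hydroxy-2,6-dimethyl-3-oxo-3,6-dihydro-2H-pyran-2-carboxylate
Product: 7 methyl (2S)-2,6,6-trimethyl-3-oxo-3,6-dihydro-2H-pyran-2-carboxylate
Conditions: AlMe3 (4 equiv), CH2Cl2, −78 to −20 °C; aq. Rochelle salt
Reagents that add atoms: trimethylaluminium, C[Al](C)C
Why: Ketal C-methylation in which the hemiketal, as its aluminium alkoxide, ionises to the ring oxocarbenium ion and takes a methyl group from aluminium at C6; no stereocentre arises because C6 then carries two methyls, and ketone and ester are slower acceptors at low temperature.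

**Step 4**
Reactants: 7 methyl (2S)-2,6,6-trimethyl-3-oxo-3,6-dihydro-2H-pyran-2-carboxylate
Product: 9 methyl (2S,5R)-5-bromo-2,6,6-trimethyl-3-oxooxane-2-carboxylate, via silyl enol ether 8 (not isolated)
Conditions: TMSBr (1.3 equiv), CH2Cl2, −78 to −30 °C; then THF, pH 5 buffer, 0 °C; crude used at once
Reagents that add atoms: bromotrimethylsilane, C[Si](C)(C)Br
Why: Conjugate addition of bromide to the silyl-activated enone, in which bromide enters C5 axially on the sofa conformer that has the C2 ester pseudoaxial (keto and ester dipoles opposed, methyl pseudoequatorial), that is anti to the ester, giving 5R with Br cis to the C2 methyl; this axial bromide has no syn-axial partner (C3 is sp2, O1 bears nothing), so the same epimer should also be the more stable one.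

**Step 5**
Reactants: 9 methyl (2S,5R)-5-bromo-2,6,6-trimethyl-3-oxooxane-2-carboxylate
Product: 10 methyl (2S,3R,5R)-5-bromo-3-hydroxy-2,6,6-trimethyloxane-2-carboxylate
Conditions: (S)-Me-CBS (0.3 equiv), BH3·THF, THF, −20 °C; MeOH quench
Reagents that add atoms: none
Why: Corey–Bakshi–Shibata reduction in which the oxazaborolidine distinguishes the quaternary C2 (large) from the C4 methylene (small), so the (S)-catalyst should deliver hydride to the face that gives the 3R carbinol (OH cis to the ester, trans to Br) under catalyst control; ester and bromide are inert to borane at this temperature.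

**Step 6**
Reactants: 10 methyl (2S,3R,5R)-5-bromo-3-hydroxy-2,6,6-trimethyloxane-2-carboxylate
Product: 11 (2S,3R,5R)-5-bromo-3-hydroxy-N-methoxy-N,2,6,6-tetramethyloxane-2-carboxamide
Conditions: MeNH(OMe)·HCl (3 equiv), i-PrMgCl (7 equiv), THF, −20 to 0 °C
Reagents that add atoms: N,O-dimethylhydroxylamine hydrochloride, CNOC.Cl
Why: Weinreb amide formation by attack of the magnesium N-methoxy-N-methylamide on the ester, run before silylation while the ester is least hindered; no stereocentre is involved.

**Step 7**
Reactants: 11 (2S,3R,5R)-5-bromo-3-hydroxy-N-methoxy-N,2,6,6-tetramethyloxane-2-carboxamide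
Product: 12 (2S,3R,5R)-5-bromo-3-[(tert-butyldimethylsilyl)oxy]-N-methoxy-N,2,6,6-tetramethyloxane-2-carboxamide
Conditions: TBSOTf, 2,6-lutidine, CH2Cl2, 0 °C to rt
Reagents that add atoms: tert-butyldimethylsilyl triflate, CC(C)(C)[Si](C)(C)OS(=O)(=O)C(F)(F)F
Why: Silylation of the hindered secondary alcohol with the silyl triflate, which guards C3–OH against retro-aldol cleavage and against participation in steps 8 to 12.

**Step 8**
Reactants: 12 (2S,3R,5R)-5-bromo-3-[(tert-butyldimethylsilyl)oxy]-N-methoxy-N,2,6,6-tetramethyloxane-2-carboxamide; 13 4-bromo-2-methylbut-1-ene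
Product: 15 1-[(2S,3R,5R)-5-bromo-3-[(tert-butyldimethylsilyl)oxy]-2,6,6-trimethyloxan-2-yl]-4-methylpent-4-en-1-one, via Grignard reagent 14 (not isolated)
Conditions: 13, Mg, I2 (cat.), THF, 40 °C; then 12, THF, 0 °C to rt; aq. NH4Cl
Reagents that add atoms: none
Why: Grignard addition to the Weinreb amide, which stops at the chelated tetrahedral adduct and releases the ketone on work-up; the neopentyl-type secondary bromide should not react with the Grignard reagent at this temperature.

**Step 9**
Reactants: 15 1-[(2S,3R,5R)-5-bromo-3-[(tert-butyldimethylsilyl)oxy]-2,6,6-trimethyloxan-2-yl]-4-methylpent-4-en-1-one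
Product: 16 (4R)-4-[(2S,3R,5R)-5-bromo-3-[(tert-butyldimethylsilyl)oxy]-2,6,6-trimethyloxan-2-yl]-7-methylocta-1,7-dien-4-ol
Conditions: allylMgBr (2 equiv), THF, −78 °C; aq. NH4Cl
Reagents that add atoms: allylmagnesium bromide, C=CC[Mg]Br
Why: Grignard allylation of the α-alkoxy ketone under Felkin–Anh control, in which the bis-tertiary ring oxygen O1 is too hindered to chelate and the silyl ether does not chelate, so allyl should add anti to the C2–O1 bond and past the C2 methyl, setting C1' as R.

**Step 10**
Reactants: 16 (4R)-4-[(2S,3R,5R)-5-bromo-3-[(tert-butyldimethylsilyl)oxy]-2,6,6-trimethyloxan-2-yl]-7-methylocta-1,7-dien-4-ol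
Product: 17 (1R)-1-[(2S,3R,5R)-5-bromo-3-[(tert-butyldimethylsilyl)oxy]-2,6,6-trimethyloxan-2-yl]-4-methylcyclohex-3-en-1-ol
Conditions: Grubbs second-generation catalyst (5 mol%), CH2Cl2 (0.01 M), 40 °C
Reagents that add atoms: none
Why: Ring-closing metathesis of the monosubstituted and the 1,1-disubstituted alkene closes the cyclohexene at C4'=C5' with loss of ethylene and touches no stereocentre.

**Step 11**
Reactants: 17 (1R)-1-[(2S,3R,5R)-5-bromo-3-[(tert-butyldimethylsilyl)oxy]-2,6,6-trimethyloxan-2-yl]-4-methylcyclohex-3-en-1-ol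
Product: 18 (1S,2S,4R)-2-bromo-4-[(2S,3R,5R)-5-bromo-3-[(tert-butyldimethylsilyl)oxy]-2,6,6-trimethyloxan-2-yl]-1-methyl-7-oxabicyclo[2.2.1]heptane
Conditions: NBS (1.1 equiv), CH2Cl2, −20 to 0 °C, dark
Reagents that add atoms: N-bromosuccinimide, O=C1CCC(=O)N1Br
Why: Bromoetherification in which the axial C1' hydroxyl can reach C4' only across the ring from its own face, so it captures the bromonium ion formed on the opposite face at the tertiary carbon (Markovnikov, anti addition) and closes the 7-oxabicyclo[2.2.1]heptane; this sets C5' (Br trans to the oxygen) and the methyl-bearing C4'.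

**Step 12**
Reactants: 18 (1S,2S,4R)-2-bromo-4-[(2S,3R,5R)-5-bromo-3-[(tert-butyldimethylsilyl)oxy]-2,6,6-trimethyloxan-2-yl]-1-methyl-7-oxabicyclo[2.2.1]heptane
Product: 20 (1R,3S,4S)-3-bromo-1-[(2S,3R,5R)-5-bromo-3-[(tert-butyldimethylsilyl)oxy]-2,6,6-trimethyloxan-2-yl]-4-chloro-4-methylcyclohexan-1-ol, via dichloroboryl ether 19 (not isolated)
Conditions: BCl3 (1 M in CH2Cl2, 1.5 equiv), CH2Cl2, −78 °C; sat. aq. NaHCO3
Reagents that add atoms: boron trichloride, ClB(Cl)Cl
Why: Proposed new method: BCl3 binds the strained bridging ether oxygen, the C4'–O bond (antiperiplanar to the endo C5'–Br bond) ionises with bromine participation as the reverse of step 11, and chloride is returned from the O–BCl3 unit on the same face to the tertiary carbon anti to bromine, so C4' is substituted with retention and Cl ends cis to the C1' oxygen and trans to Br; the closest known reactions are the boron trihalide cleavage of 7-oxabicyclo[2.2.1]heptanes to 4-halocyclohexanols and substitutions with retention through neighbouring-bromine participation.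

**Step 13**
Reactants: 20 (1R,3S,4S)-3-bromo-1-[(2S,3R,5R)-5-bromo-3-[(tert-butyldimethylsilyl)oxy]-2,6,6-trimethyloxan-2-yl]-4-chloro-4-methylcyclohexan-1-ol
Product: 21 (1R,3S,4S)-3-bromo-1-[(2S,3R,5R)-5-bromo-3-hydroxy-2,6,6-trimethyloxan-2-yl]-4-chloro-4-methylcyclohexan-1-ol
Conditions: HF·pyridine, THF, pyridine, 0 °C to rt
Reagents that add atoms: none
Why: Cleavage of the silyl ether by fluoride under mildly acidic conditions, which should leave the tertiary chloride and both secondary bromides untouched.

**Compound list**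

1 | 2-methylfuran | Cc1ccco1 | starting material
2 | methyl pyruvate | CC(=O)C(=O)OC | starting material
3 | methyl (2S)-2-hydroxy-2-(5-methylfuran-2-yl)propanoate | O[C@](C)(C(=O)OC)c1ccc(C)o1 | intermediate
4 | methyl (2S)-2-(2,5-dimethoxy-5-methyl-2,5-dihydrofuran-2-yl)-2-hydroxypropanoate (ring diastereomers) | O[C@](C)(C(=O)OC)C1(OC)C=CC(C)(OC)O1 | intermediate (not isolated)
5 | methyl (2S,4Z)-2-hydroxy-2-methyl-3,6-dioxohept-4-enoate | O[C@](C)(C(=O)OC)C(=O)/C=C\C(C)=O | intermediate (not isolated)
6 | methyl (2S)-6-hydroxy-2,6-dimethyl-3-oxo-3,6-dihydro-2H-pyran-2-carboxylate (one anomer drawn) | C[C@@]1(O)O[C@](C)(C(=O)OC)C(=O)C=C1 | intermediate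
7 | methyl (2S)-2,6,6-trimethyl-3-oxo-3,6-dihydro-2H-pyran-2-carboxylate | CC1(C)O[C@](C)(C(=O)OC)C(=O)C=C1 | intermediate
8 | methyl (2S,5R)-5-bromo-2,6,6-trimethyl-3-[(trimethylsilyl)oxy]-5,6-dihydro-2H-pyran-2-carboxylate | CC1(C)O[C@](C)(C(=O)OC)C(O[Si](C)(C)C)=C[C@H]1Br | intermediate (not isolated)
9 | methyl (2S,5R)-5-bromo-2,6,6-trimethyl-3-oxooxane-2-carboxylate | CC1(C)O[C@](C)(C(=O)OC)C(=O)C[C@H]1Br | intermediate
10 | methyl (2S,3R,5R)-5-bromo-3-hydroxy-2,6,6-trimethyloxane-2-carboxylate | CC1(C)O[C@](C)(C(=O)OC)[C@H](O)C[C@H]1Br | intermediate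
11 | (2S,3R,5R)-5-bromo-3-hydroxy-N-methoxy-N,2,6,6-tetramethyloxane-2-carboxamide | CC1(C)O[C@](C)(C(=O)N(C)OC)[C@H](O)C[C@H]1Br | intermediate
12 | (2S,3R,5R)-5-bromo-3-[(tert-butyldimethylsilyl)oxy]-N-methoxy-N,2,6,6-tetramethyloxane-2-carboxamide | CC1(C)O[C@](C)(C(=O)N(C)OC)[C@H](O[Si](C)(C)C(C)(C)C)C[C@H]1Br | intermediate
13 | 4-bromo-2-methylbut-1-ene | C=C(C)CCBr | starting material
14 | (3-methylbut-3-en-1-yl)magnesium bromide | C=C(C)CC[Mg]Br | intermediate (not isolated)
15 | 1-[(2S,3R,5R)-5-bromo-3-[(tert-butyldimethylsilyl)oxy]-2,6,6-trimethyloxan-2-yl]-4-methylpent-4-en-1-one | CC1(C)O[C@](C)(C(=O)CCC(C)=C)[C@H](O[Si](C)(C)C(C)(C)C)C[C@H]1Br | intermediate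
16 | (4R)-4-[(2S,3R,5R)-5-bromo-3-[(tert-butyldimethylsilyl)oxy]-2,6,6-trimethyloxan-2-yl]-7-methylocta-1,7-dien-4-ol | CC1(C)O[C@](C)([C@@](CC=C)(O)CCC(C)=C)[C@H](O[Si](C)(C)C(C)(C)C)C[C@H]1Br | intermediate
17 | (1R)-1-[(2S,3R,5R)-5-bromo-3-[(tert-butyldimethylsilyl)oxy]-2,6,6-trimethyloxan-2-yl]-4-methylcyclohex-3-en-1-ol | CC1(C)O[C@](C)([C@@]2(O)CCC(C)=CC2)[C@H](O[Si](C)(C)C(C)(C)C)C[C@H]1Br | intermediate
18 | (1S,2S,4R)-2-bromo-4-[(2S,3R,5R)-5-bromo-3-[(tert-butyldimethylsilyl)oxy]-2,6,6-trimethyloxan-2-yl]-1-methyl-7-oxabicyclo[2.2.1]heptane | CC1(C)O[C@](C)([C@@]2(O3)CC[C@@]3(C)[C@@H](Br)C2)[C@H](O[Si](C)(C)C(C)(C)C)C[C@H]1Br | intermediate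
19 | O-dichloroboryl ether of 20 (alkoxydichloroborane at C1') | CC1(C)O[C@](C)([C@@]2(OB(Cl)Cl)CC[C@](C)(Cl)[C@@H](Br)C2)[C@H](O[Si](C)(C)C(C)(C)C)C[C@H]1Br | intermediate (not isolated)
20 | (1R,3S,4S)-3-bromo-1-[(2S,3R,5R)-5-bromo-3-[(tert-butyldimethylsilyl)oxy]-2,6,6-trimethyloxan-2-yl]-4-chloro-4-methylcyclohexan-1-ol | CC1(C)O[C@](C)([C@@]2(O)CC[C@](C)(Cl)[C@@H](Br)C2)[C@H](O[Si](C)(C)C(C)(C)C)C[C@H]1Br | intermediate
21 | (1R,3S,4S)-3-bromo-1-[(2S,3R,5R)-5-bromo-3-hydroxy-2,6,6-trimethyloxan-2-yl]-4-chloro-4-methylcyclohexan-1-ol | CC1(C)O[C@](C)([C@@]2(O)CC[C@](C)(Cl)[C@@H](Br)C2)[C@H](O)C[C@H]1Br | target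

**Total step count:** 13
**Longest linear sequence:** 13 steps (from 1 and 2 to 21; bromide 13 enters in step 8)

**Steps most likely to fail**

1. Step 12 (proposed new method). After ionisation of the C4'–O bond, chloride may open the bromonium ion at the secondary carbon C5' (the diaxial mode). Bromine may also be handed to chloride, so that the alkene re-forms and is halogenated from the other face. The Lewis acid may instead ionise the C1'–O bond or the β-bromo tertiary ether bond C6–O1 of the pyran.
   Fallback (known reactions only): it sets out from cyclohexenol 17 and avoids the bridged ether. The tertiary hydroxyl is silylated with triethylsilyl triflate and 2,6-lutidine to give the triethylsilyl ether F1. The axial silyloxy group then shields the alkene face syn to it. Tetrabutylammonium dichlorobromate in CH2Cl2 at low temperature should therefore form the bromonium ion on the opposite face, and chloride should open it at the tertiary carbon (anti, Markovnikov interhalogen addition) to give the bis-silyl ether F2 of the target. This addition runs against the usual preference for diaxial opening, so the bromochloride isomers may have to be separated. HF·pyridine then removes both silyl groups, and the route is rejoined at target 21.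

2. Step 3. Methyl transfer to the C3 carbonyl, or proton loss from the oxocarbenium ion to an exocyclic enol ether, may outrun methylation at C6, because the cation is conjugated with the enone and ionises reluctantly.
   Fallback: it sets out from hemiketal 6. Diethylaminosulfur trifluoride in CH2Cl2 at −78 °C exchanges the hemiketal hydroxyl for fluoride to give the anomeric fluoride F3. Trimethylaluminium then ionises the C–F bond at −78 °C (the C-glycosylation of glycosyl fluorides with organoaluminium reagents), where carbonyl addition should not compete, and transfers methyl. The route is rejoined at enone 7.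

3. Step 9. The very fast allyl Grignard addition may show poor facial selectivity, or chelation through O1 may direct allyl to the other ketone face and give the C1' epimer.
   Fallback: it sets out from Weinreb amide 12 and introduces the two chains in the opposite order. Allylmagnesium bromide at −78 °C gives the allyl ketone F4, which is kept cold and used at once to avoid conjugation of the alkene. Grignard reagent 14 is then added. The facial preference that gave the wrong epimer in step 9 now places the two chains in the required arrangement, and the route is rejoined at diene 16.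

**Further compounds**

F1 | step 12 | {[(1R)-1-[(2S,3R,5R)-5-bromo-3-[(tert-butyldimethylsilyl)oxy]-2,6,6-trimethyloxan-2-yl]-4-methylcyclohex-3-en-1-yl]oxy}triethylsilane | CC1(C)O[C@](C)([C@@]2(O[Si](CC)(CC)CC)CCC(C)=CC2)[C@H](O[Si](C)(C)C(C)(C)C)C[C@H]1Br
F2 | step 12 | {[(1R,3S,4S)-3-bromo-1-[(2S,3R,5R)-5-bromo-3-[(tert-butyldimethylsilyl)oxy]-2,6,6-trimethyloxan-2-yl]-4-chloro-4-methylcyclohexyl]oxy}triethylsilane | CC1(C)O[C@](C)([C@@]2(O[Si](CC)(CC)CC)CC[C@](C)(Cl)[C@@H](Br)C2)[C@H](O[Si](C)(C)C(C)(C)C)C[C@H]1Br
F3 | step 3 | methyl (2S)-6-fluoro-2,6-dimethyl-3-oxo-3,6-dihydro-2H-pyran-2-carboxylate (anomer mixture) | CC1(F)O[C@](C)(C(=O)OC)C(=O)C=C1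
F4 | step 9 | 1-[(2S,3R,5R)-5-bromo-3-[(tert-butyldimethylsilyl)oxy]-2,6,6-trimethyloxan-2-yl]but-3-en-1-one | CC1(C)O[C@](C)(C(=O)CC=C)[C@H](O[Si](C)(C)C(C)(C)C)C[C@H]1Br
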